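To the colleague who asked for a quick number on this flask: here is our reckoning from the earlier runs, before we set it beside your hunch.

common to all: starting material 0.020 M

| charge | reagent | free catalyst | remark |
|---|---|---|---|
| Wednesday's | 0.018 M | 10 µM | run made earlier |
| Monday's | 0.018 M | 15 µM | run made earlier |
| Tuesday's | 0.036 M | 20 µM | run made earlier |
| flask | 0.0180 M | 20 µM |  |

| run | time / h | target / % |
|---|---|---|
| Wednesday's | 0.417 | 3.0 |
| Wednesday's | 0.667 | 5.2 |
| Wednesday's | 1.33 | 9.7 |
| Wednesday's | 2.50 | 16.2 |
| Wednesday's | 5.00 | 28.1 |
| Monday's | 0.417 | 2.5 |
| Monday's | 0.667 | 6.6 |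
| Monday's | 1.33 | 12.1 |
| Monday's | 2.50 | 22.1 |
| Monday's | 5.00 | 38.6 |
| Tuesday's | 0.417 | 7.3 |
| Tuesday's | 0.667 | 12.9 |
| Tuesday's | 1.33 | 23.3 |
| Tuesday's | 2.50 | 41.6 |
| Tuesday's | 5.00 | 70.7 |

(each reading ± 0.5 percentage points)

- what was read earlier has a scatter of 0.5 percentage points, one standard deviation

- factor on the rate of making target when 10% of the starting material are converted if reagent is charged twice over
- factor on the rate when 10% of the starting material are converted if free catalyst is charged at 200 µM instead

Wednesday's and Monday's runs differ in catalyst charge, 10 µM against 15 µM, so we sum all the readings of each and divide the logarithm of the factor on target by the logarithm of the factor on catalyst, which gives the reading 0.679, and this slope of log rate on log catalyst charged, the catalyst order, is what we carry. Taken from 20 µM up to 200 µM, it puts the factor on the rate at 4.77. Tuesday's run is the doubled flask itself, with twice the reagent at 20 µM of catalyst, so we raise Monday's readings by 1.22 to that catalyst charge, and over the readings up to 1.33 h, which bracket the conversion asked about, Tuesday's target then stands at 1.69 times Monday's, our factor for doubling the reagent.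

Your hunch, the forecast, stands at 2 for the reagent and 1.9 for the catalyst, reading the runs as “a catalyst-saturated step relieved as starting material falls”.

The flask gives 1.68 on doubling the reagent and 4.46 at 200 µM, an order of 0.649 over that span against our 0.679.

    reagent + free catalyst → catalyst intermediate A (k = 19700 M⁻¹ h⁻¹)
    starting material + catalyst intermediate A ⇌ catalyst intermediate B (K = 138 M⁻¹, k = 31200 M⁻¹ h⁻¹)
    catalyst intermediate B → catalyst intermediate C (k = 5890 h⁻¹)
    catalyst intermediate C → free catalyst + target (k = 1200 h⁻¹)
    2 free catalyst ⇌ resting dimer, settled at all times (K = 79000 M⁻¹)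

In the flask at 1.76 h, catalyst intermediate C is made at 1.00 times the rate at which it is used up, each step taken net, and catalyst intermediate B at 1.00 times. The off-cycle resting dimer holds 36.0% of the catalyst in the flask at 0.893 h, when 10% of the starting material are converted, and with 200 µM its share at the same conversion is 71.5%.

The numbers in the tables are calculated on assumed constants.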